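A direct plan would close the two flavanone halves separately by catalytic asymmetric oxa-Michael addition,
convert the 4-methoxyphenyl half into the 3-bromo β-keto ester A1 and the other half into the silyl enol ether A2,
and join them at C3–C3'' by a radical alkylation to A3, followed by hydrogenolysis and decarboxylation.
Its weakest steps would be (a) the fragment union, which would have to build a quaternary carbon between two hindered ring carbons while C3'' is set by substrate bias alone;
(b) the final decarboxylative protonation, which would have to deliver the less stable 2,3-cis ring kinetically with nothing that enforces the face;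
(c) the carrying of C2 through several steps in β-keto ester flavanones that would racemise by retro-oxa-Michael opening.

The C2–C3–C3''–C2'' chain is read as succinic acid aldolised twice, and each ring A, which carries O1 (at C8a) and the C4 acyl carbon (at C4a) on neighbouring carbons with C5–O beside C4a, as 3,5-bis(benzyloxy)benzyne. Two auxiliary-controlled aldol reactions on a succinyl bis-thioimide set all four stereocentres in open-chain form: syn for unit 1 (4-methoxyphenyl), anti for unit 2 (4-hydroxyphenyl). In the key step both pyranone rings close at once: each alkoxide adds to the aryne and the aryl anion is trapped by the adjacent Weinreb amide, with retention everywhere. No C3–C3'' coupling, kinetic protonation or base-labile flavanone intermediate remains.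

Key step: step 8

Locants: unit 1 is the 4-methoxyphenyl flavanone (O1, C2–C8a, rings A and C); unit 2 is the 4-hydroxyphenyl flavanone (double-primed locants, rings A'' and C'').
Assumption: in the magnesium-catalysed anti-aldol of step 2 the thione sulfur is taken not to chelate magnesium, so that the enolate face attacked is the one used by the boron aldol of step 3; compounds 1, 2, 4, 6 and 10 are taken as commercial.

**Step 1**
Reactants: 1 succinyl chloride + 2 (4S)-4-benzyl-1,3-thiazolidine-2-thione (2 equiv)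
Product: 3 1,4-bis[(4S)-4-benzyl-2-thioxo-1,3-thiazolidin-3-yl]butane-1,4-dione
Conditions: Et3N (2.4 equiv), CH2Cl2, −20 → 0 °C
Reagents that add atoms: none
Why: N-acylation of the thiazolidinethione by the diacid chloride should give the C2-symmetric bis-thioimide, whose two activated acyl groups serve first as aldol donors and later as leaving groups.

**Step 2**
Reactants: 3 (1.5 equiv) + 4 4-(benzyloxy)benzaldehyde
Product: 5 (2S)-2-{(R)-[4-(benzyloxy)phenyl][(trimethylsilyl)oxy]methyl}-1,4-bis[(4S)-4-benzyl-2-thioxo-1,3-thiazolidin-3-yl]butane-1,4-dione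
Conditions: MgBr2·OEt2 (15 mol%), Et3N (2 equiv), TMSCl (1.5 equiv), EtOAc, rt; Et3N-deactivated silica
Reagents that add atoms: chlorotrimethylsilane, C[Si](C)(C)Cl
Why: Magnesium-halide-catalysed direct anti-aldol reaction of an N-acylthiazolidinethione, in which the non-chelated Z-enolate should be attacked on the face away from the benzyl group (C3'' S) through a boat-like arrangement that places the aryl carbinol anti (C2'' R), while silylation of the aldolate turns the catalyst over and the branched mono-adduct enolises more slowly than 3, which limits double addition.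

**Step 3**
Reactants: 5 + 6 4-methoxybenzaldehyde
Product: 7 (2S,3S)-2-{(R)-[4-(benzyloxy)phenyl][(trimethylsilyl)oxy]methyl}-3-[(S)-hydroxy(4-methoxyphenyl)methyl]-1,4-bis[(4S)-4-benzyl-2-thioxo-1,3-thiazolidin-3-yl]butane-1,4-dione
Conditions: Bu2BOTf (1.2 equiv), i-Pr2NEt (1.4 equiv), CH2Cl2, −78 → 0 °C; 6 (1.5 equiv), −78 → −20 °C; pH 7 buffer/MeOH (no peroxide)
Reagents that add atoms: none
Why: Boron-mediated syn-aldol reaction of a chiral N-acyl imide (Evans aldol), in which the Z-dibutylboron enolate should form at the only CH2 (the C3''–H is held in the imide plane by allylic strain) and react through a dipole-opposed Zimmerman–Traxler chair on the face away from the benzyl group, giving C3 (S) and C2 (S) syn on the same enolate face as in step 2, so that C3 and C3'' come out alike.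

**Step 4**
Reactants: 7
Product: 9 (2S,3S)-2-{(R)-[4-(benzyloxy)phenyl](hydroxy)methyl}-3-[(S)-hydroxy(4-methoxyphenyl)methyl]-N1,N4-dimethoxy-N1,N4-dimethylbutanediamide, via TMS ether bis-Weinreb amide 8 (not isolated)
Conditions: Me(MeO)NH·HCl (6 equiv), AlMe3 (6 equiv), CH2Cl2, −20 → 0 °C; aq. KNaC4H4O6; then citric acid, MeOH, 0 °C
Reagents that add atoms: N,O-dimethylhydroxylamine hydrochloride, CNOC.Cl
Why: Aluminium amide aminolysis (Weinreb transamidation) should displace both thiazolidinethiones, and open any γ-lactone formed by closure of the free hydroxyl onto a thioimide, to give amides that cannot lactonise, after which mild acidic methanolysis removes the TMS group without ionising the benzylic C–O bonds.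

**Step 5**
Reactants: 10 3,5-bis(benzyloxy)phenol
Product: 11 3,5-bis(benzyloxy)phenyl N-isopropylcarbamate
Conditions: i-PrNCO (1.5 equiv), Et3N (0.2 equiv), CH2Cl2, rt
Reagents that add atoms: isopropyl isocyanate, CC(C)N=C=O
Why: Addition of the phenol to the isocyanate should give the secondary carbamate, a strong directing group for metalation that is later removed under mild base.

**Step 6**
Reactants: 11
Product: 14 3,5-bis(benzyloxy)-2-(trimethylsilyl)phenyl N-isopropylcarbamate, via N-TBS carbamate 12 (not isolated), via N-TBS 2-silyl carbamate 13 (not isolated)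
Conditions: TBSOTf (1.1 equiv), TMEDA (1.1 equiv), Et2O, 0 °C → rt; n-BuLi (2 equiv), TMEDA (2 equiv), −78 °C; TMSCl (3 equiv), −78 °C → rt; aq. NaHSO4
Reagents that add atoms: chlorotrimethylsilane, C[Si](C)(C)Cl; tert-butyldimethylsilyl triflate, CC(C)(C)[Si](C)(C)OS(=O)(=O)C(F)(F)F (its silyl group is present only in 12 and 13)
Why: Directed ortho-metalation, in which the N-silylated carbamate should direct lithiation to C2, the position flanked by the carbamate and a benzyloxy group, faster than to the other ring positions or the benzylic CH2, and the aryllithium is silylated at −78 °C before anionic Fries rearrangement can set in.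

**Step 7**
Reactants: 14
Product: 16 3,5-bis(benzyloxy)-2-(trimethylsilyl)phenyl trifluoromethanesulfonate, via silyl phenol 15 (not isolated)
Conditions: Et2NH (1.5 equiv), DBU (1.5 equiv), MeCN, 40 °C; then PhNTf2 (1.5 equiv), rt
Reagents that add atoms: N-phenylbis(trifluoromethanesulfonimide), O=S(=O)(N(c1ccccc1)S(=O)(=O)C(F)(F)F)C(F)(F)F
Why: Base-induced E1cB cleavage of the secondary carbamate (the isocyanate is trapped by Et2NH as a urea) and triflation of the phenoxide should give the ortho-silylaryl triflate that releases the aryne on treatment with fluoride.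

**Step 8**
Reactants: 9 + 16 (2.6 equiv)
Product: 19 (2S,3S)-5,7-bis(benzyloxy)-3-{(2R,3S)-5,7-bis(benzyloxy)-2-[4-(benzyloxy)phenyl]-4-oxochroman-3-yl}-2-(4-methoxyphenyl)chroman-4-one, via aryne 17 (not isolated), via bis-hemiaminal 18 (not isolated)
Conditions: NaH (2.2 equiv), THF, 0 °C; then 16, CsF (6 equiv), 18-crown-6 (6 equiv), THF, 0 °C → rt; sat. aq. NH4Cl, then pH 4 buffer
Reagents that add atoms: none
Why: Proposed new method: fluoride-induced 1,2-elimination of 16 gives aryne 17, which is polarised by its C3 benzyloxy group so that each sodium alkoxide of 9 adds at C1, the aryne carbon remote from that group, leaving the carbanion at C2 beside it; this aryl anion attacks the Weinreb amide of its own aldol unit to give the tetrahedral adduct 18, which collapses to the ketone only on quench. The closest known reaction type is the aryne annulation of salicylates to xanthones (nucleophilic addition followed by intramolecular acyl capture), here transferred to an aliphatic β-hydroxy amide. Each pyranone ring (ring C and ring C'') is closed by intermolecular O1–C8a bond formation followed by 6-exo-trig C4–C4a acylation, the seven-membered alternative through the other amide being slower. No new stereocentre is formed and no bond at C2, C3, C3'' or C2'' is broken, so the syn unit should become the 2,3-cis ring (2S,3S) and the anti unit the 2,3-trans ring (2''R,3''S) with retention. The step needs regioselective aryne addition, secured by the inductive effect of the flanking C–O bond, and acyl capture in preference to protonation of the aryl anion, secured by the preformed, proton-free dialkoxide; the masked ketones and the amide-level acidity of C3–H and C3''–H exclude epimerisation and retro-oxa-Michael opening.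

**Step 9**
Reactants: 19
Product: 20 (2S,3S)-5,7-dihydroxy-3-[(2R,3S)-5,7-dihydroxy-2-(4-hydroxyphenyl)-4-oxochroman-3-yl]-2-(4-methoxyphenyl)chroman-4-one
Conditions: H2 (1 atm), 10% Pd/C, EtOAc/MeOH 1:1, rt
Reagents that add atoms: none
Why: Hydrogenolysis of the five primary benzyl ethers under neutral conditions should leave the 4'-methyl ether, the more slowly cleaved secondary O1–C2 and O1''–C2'' bonds and all four stereocentres, including the epimerisable 2,3-cis ring, untouched.

**Compound list**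
1 | succinyl chloride | ClC(=O)CCC(=O)Cl | starting material
2 | (4S)-4-benzyl-1,3-thiazolidine-2-thione | S=C1N[C@@H](Cc2ccccc2)CS1 | starting material
3 | 1,4-bis[(4S)-4-benzyl-2-thioxo-1,3-thiazolidin-3-yl]butane-1,4-dione | O=C(CCC(=O)N1[C@@H](Cc2ccccc2)CSC1=S)N1[C@@H](Cc2ccccc2)CSC1=S | intermediate
4 | 4-(benzyloxy)benzaldehyde | O=Cc1ccc(OCc2ccccc2)cc1 | starting material
5 | (2S)-2-{(R)-[4-(benzyloxy)phenyl][(trimethylsilyl)oxy]methyl}-1,4-bis[(4S)-4-benzyl-2-thioxo-1,3-thiazolidin-3-yl]butane-1,4-dione | O=C(C[C@H](C(=O)N1[C@@H](Cc2ccccc2)CSC1=S)[C@@H](O[Si](C)(C)C)c1ccc(OCc2ccccc2)cc1)N1[C@@H](Cc2ccccc2)CSC1=S | intermediate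
6 | 4-methoxybenzaldehyde | COc1ccc(C=O)cc1 | starting material
7 | (2S,3S)-2-{(R)-[4-(benzyloxy)phenyl][(trimethylsilyl)oxy]methyl}-3-[(S)-hydroxy(4-methoxyphenyl)methyl]-1,4-bis[(4S)-4-benzyl-2-thioxo-1,3-thiazolidin-3-yl]butane-1,4-dione | COc1ccc(cc1)[C@@H](O)[C@@H](C(=O)N1[C@@H](Cc2ccccc2)CSC1=S)[C@H](C(=O)N1[C@@H](Cc2ccccc2)CSC1=S)[C@@H](O[Si](C)(C)C)c1ccc(OCc2ccccc2)cc1 | intermediate
8 | (2S,3S)-2-{(R)-[4-(benzyloxy)phenyl][(trimethylsilyl)oxy]methyl}-3-[(S)-hydroxy(4-methoxyphenyl)methyl]-N1,N4-dimethoxy-N1,N4-dimethylbutanediamide | COc1ccc(cc1)[C@@H](O)[C@@H](C(=O)N(C)OC)[C@H](C(=O)N(C)OC)[C@@H](O[Si](C)(C)C)c1ccc(OCc2ccccc2)cc1 | intermediate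
9 | (2S,3S)-2-{(R)-[4-(benzyloxy)phenyl](hydroxy)methyl}-3-[(S)-hydroxy(4-methoxyphenyl)methyl]-N1,N4-dimethoxy-N1,N4-dimethylbutanediamide | COc1ccc(cc1)[C@@H](O)[C@@H](C(=O)N(C)OC)[C@H](C(=O)N(C)OC)[C@@H](O)c1ccc(OCc2ccccc2)cc1 | intermediate
10 | 3,5-bis(benzyloxy)phenol | Oc1cc(OCc2ccccc2)cc(OCc2ccccc2)c1 | starting material
11 | 3,5-bis(benzyloxy)phenyl N-isopropylcarbamate | CC(C)NC(=O)Oc1cc(OCc2ccccc2)cc(OCc2ccccc2)c1 | intermediate
12 | 3,5-bis(benzyloxy)phenyl N-(tert-butyldimethylsilyl)-N-isopropylcarbamate | CC(C)N(C(=O)Oc1cc(OCc2ccccc2)cc(OCc2ccccc2)c1)[Si](C)(C)C(C)(C)C | intermediate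
13 | 3,5-bis(benzyloxy)-2-(trimethylsilyl)phenyl N-(tert-butyldimethylsilyl)-N-isopropylcarbamate | CC(C)N(C(=O)Oc1cc(OCc2ccccc2)cc(OCc2ccccc2)c1[Si](C)(C)C)[Si](C)(C)C(C)(C)C | intermediate
14 | 3,5-bis(benzyloxy)-2-(trimethylsilyl)phenyl N-isopropylcarbamate | CC(C)NC(=O)Oc1cc(OCc2ccccc2)cc(OCc2ccccc2)c1[Si](C)(C)C | intermediate
15 | 3,5-bis(benzyloxy)-2-(trimethylsilyl)phenol | Oc1cc(OCc2ccccc2)cc(OCc2ccccc2)c1[Si](C)(C)C | intermediate
16 | 3,5-bis(benzyloxy)-2-(trimethylsilyl)phenyl trifluoromethanesulfonate | C[Si](C)(C)c1c(OCc2ccccc2)cc(OCc2ccccc2)cc1OS(=O)(=O)C(F)(F)F | intermediate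
17 | 3,5-bis(benzyloxy)benzyne (1,2-didehydro-3,5-bis(benzyloxy)benzene) | C1#CC(OCc2ccccc2)=CC(OCc2ccccc2)=C1 | intermediate
18 | (2S,3S)-5,7-bis(benzyloxy)-3-{(2R,3S)-5,7-bis(benzyloxy)-2-[4-(benzyloxy)phenyl]-4-hydroxy-4-[methoxy(methyl)amino]chroman-3-yl}-4-[methoxy(methyl)amino]-2-(4-methoxyphenyl)chroman-4-ol (present as its dialkoxide; C4 and C4'' undefined) | COc1ccc([C@H]2Oc3cc(OCc4ccccc4)cc(OCc4ccccc4)c3C(O)(N(C)OC)[C@H]2[C@@H]2C(O)(N(C)OC)c3c(OCc4ccccc4)cc(OCc4ccccc4)cc3O[C@H]2c2ccc(OCc3ccccc3)cc2)cc1 | intermediate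
19 | (2S,3S)-5,7-bis(benzyloxy)-3-{(2R,3S)-5,7-bis(benzyloxy)-2-[4-(benzyloxy)phenyl]-4-oxochroman-3-yl}-2-(4-methoxyphenyl)chroman-4-one | COc1ccc([C@H]2Oc3cc(OCc4ccccc4)cc(OCc4ccccc4)c3C(=O)[C@H]2[C@@H]2C(=O)c3c(OCc4ccccc4)cc(OCc4ccccc4)cc3O[C@H]2c2ccc(OCc3ccccc3)cc2)cc1 | intermediate
20 | (2S,3S)-5,7-dihydroxy-3-[(2R,3S)-5,7-dihydroxy-2-(4-hydroxyphenyl)-4-oxochroman-3-yl]-2-(4-methoxyphenyl)chroman-4-one | COc1ccc([C@H]2Oc3cc(O)cc(O)c3C(=O)[C@H]2[C@@H]2C(=O)c3c(O)cc(O)cc3O[C@H]2c2ccc(O)cc2)cc1 | target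

Total: 9 steps. Longest linear sequence: 6 steps (1, 2, 3, 4, 8, 9); the aryne precursor branch (5–7) joins at step 8.

**Steps most likely to fail**

Step 8 (the aryl anion may be quenched by proton transfer before acyl capture, the dialkoxide may undergo retro-aldol cleavage, or adduct 18 may be arylated further). The fallback sets out from 16 and 9 and returns at 19 through 18. Generation of the aryne from 16 in the presence of I2 (CsF, MeCN) would give 1,5-bis(benzyloxy)-2,3-diiodobenzene F1 by the known 1,2-diiodination of arynes. Ullmann-type O-arylation of diol 9 with F1 (CuI, 3,4,7,8-tetramethyl-1,10-phenanthroline, Cs2CO3, toluene, 90 °C), at the less hindered iodide remote from the benzyloxy group, would give (2S,3S)-2-{(R)-[4-(benzyloxy)phenyl][3,5-bis(benzyloxy)-2-iodophenoxy]methyl}-3-{(S)-[3,5-bis(benzyloxy)-2-iodophenoxy](4-methoxyphenyl)methyl}-N1,N4-dimethoxy-N1,N4-dimethylbutanediamide F2 with retention at C2 and C2''. Iodine–magnesium exchange (i-PrMgCl·LiCl, THF, −40 °C) and Parham-type cyclisation of each arylmagnesium onto its Weinreb amide would then give 18 and, on quench, 19. The same aryl anion would thus be made by halogen–metal exchange instead of by addition to the aryne.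

Step 3 (poor facial selectivity if the auxiliary and the neighbouring C3'' centre are mismatched, or slow enolisation beside the branched carbon). The fallback sets out from 3 and returns at 9, with the order of the two aldol reactions reversed so that the chair-type syn aldol runs on the unbranched substrate. Boron aldol of 3 with 6 (Bu2BOTf, i-Pr2NEt) would give (2S)-1,4-bis[(4S)-4-benzyl-2-thioxo-1,3-thiazolidin-3-yl]-2-[(S)-hydroxy(4-methoxyphenyl)methyl]butane-1,4-dione F3, silylated at once (TESOTf, 2,6-lutidine) to its triethylsilyl ether F4. The magnesium-catalysed anti-aldol of F4 with 4 (conditions of step 2) would give the bis-silyl ether bis-thioimide F5. Aluminium amide aminolysis as in step 4 would give the bis-silyl ether bis-Weinreb amide F6, and HF·pyridine (THF, 0 °C) would release 9.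

Step 2 (insufficient anti or facial selectivity, or double addition). The fallback sets out from 3 and returns at 5, replacing the direct anti-aldol by a syn aldol with inversion of the carbinol through its ketone. Boron aldol of 3 with 4 would give the syn adduct (2S)-2-{(S)-[4-(benzyloxy)phenyl](hydroxy)methyl}-1,4-bis[(4S)-4-benzyl-2-thioxo-1,3-thiazolidin-3-yl]butane-1,4-dione F7. Dess–Martin oxidation would give (2S)-2-[4-(benzyloxy)benzoyl]-1,4-bis[(4S)-4-benzyl-2-thioxo-1,3-thiazolidin-3-yl]butane-1,4-dione F8, whose C3'' centre is protected from enolisation by allylic strain. Corey–Bakshi–Shibata reduction ((S)-2-methyl-CBS-oxazaborolidine, catecholborane, toluene, −78 °C; aryl as the large group, ketone reduced faster than the thioimides) would give the anti alcohol (2S)-2-{(R)-[4-(benzyloxy)phenyl](hydroxy)methyl}-1,4-bis[(4S)-4-benzyl-2-thioxo-1,3-thiazolidin-3-yl]butane-1,4-dione F9. Silylation (TMSCl, imidazole) would give 5; F7 and F9 would be handled cold and carried on at once to avoid lactonisation onto the distal thioimide.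

**Further compounds**
F1 | step 8 | 1,5-bis(benzyloxy)-2,3-diiodobenzene | Ic1cc(OCc2ccccc2)cc(OCc2ccccc2)c1I
F2 | step 8 | (2S,3S)-2-{(R)-[4-(benzyloxy)phenyl][3,5-bis(benzyloxy)-2-iodophenoxy]methyl}-3-{(S)-[3,5-bis(benzyloxy)-2-iodophenoxy](4-methoxyphenyl)methyl}-N1,N4-dimethoxy-N1,N4-dimethylbutanediamide | COc1ccc(cc1)[C@@H](Oc1cc(OCc2ccccc2)cc(OCc2ccccc2)c1I)[C@@H](C(=O)N(C)OC)[C@H](C(=O)N(C)OC)[C@@H](Oc1cc(OCc2ccccc2)cc(OCc2ccccc2)c1I)c1ccc(OCc2ccccc2)cc1
F3 | step 3 | (2S)-1,4-bis[(4S)-4-benzyl-2-thioxo-1,3-thiazolidin-3-yl]-2-[(S)-hydroxy(4-methoxyphenyl)methyl]butane-1,4-dione | COc1ccc(cc1)[C@@H](O)[C@@H](C(=O)N1[C@@H](Cc2ccccc2)CSC1=S)CC(=O)N1[C@@H](Cc2ccccc2)CSC1=S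
F4 | step 3 | (2S)-1,4-bis[(4S)-4-benzyl-2-thioxo-1,3-thiazolidin-3-yl]-2-[(S)-(4-methoxyphenyl)(triethylsilyloxy)methyl]butane-1,4-dione | COc1ccc(cc1)[C@@H](O[Si](CC)(CC)CC)[C@@H](C(=O)N1[C@@H](Cc2ccccc2)CSC1=S)CC(=O)N1[C@@H](Cc2ccccc2)CSC1=S
F5 | step 3 | (2S,3S)-2-{(R)-[4-(benzyloxy)phenyl](trimethylsilyloxy)methyl}-1,4-bis[(4S)-4-benzyl-2-thioxo-1,3-thiazolidin-3-yl]-3-[(S)-(4-methoxyphenyl)(triethylsilyloxy)methyl]butane-1,4-dione | COc1ccc(cc1)[C@@H](O[Si](CC)(CC)CC)[C@@H](C(=O)N1[C@@H](Cc2ccccc2)CSC1=S)[C@H](C(=O)N1[C@@H](Cc2ccccc2)CSC1=S)[C@@H](O[Si](C)(C)C)c1ccc(OCc2ccccc2)cc1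
F6 | step 3 | (2S,3S)-2-{(R)-[4-(benzyloxy)phenyl](trimethylsilyloxy)methyl}-N1,N4-dimethoxy-3-[(S)-(4-methoxyphenyl)(triethylsilyloxy)methyl]-N1,N4-dimethylbutanediamide | COc1ccc(cc1)[C@@H](O[Si](CC)(CC)CC)[C@@H](C(=O)N(C)OC)[C@H](C(=O)N(C)OC)[C@@H](O[Si](C)(C)C)c1ccc(OCc2ccccc2)cc1
F7 | step 2 | (2S)-2-{(S)-[4-(benzyloxy)phenyl](hydroxy)methyl}-1,4-bis[(4S)-4-benzyl-2-thioxo-1,3-thiazolidin-3-yl]butane-1,4-dione | O=C(C[C@H](C(=O)N1[C@@H](Cc2ccccc2)CSC1=S)[C@H](O)c1ccc(OCc2ccccc2)cc1)N1[C@@H](Cc2ccccc2)CSC1=S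
F8 | step 2 | (2S)-2-[4-(benzyloxy)benzoyl]-1,4-bis[(4S)-4-benzyl-2-thioxo-1,3-thiazolidin-3-yl]butane-1,4-dione | O=C(C[C@H](C(=O)N1[C@@H](Cc2ccccc2)CSC1=S)C(=O)c1ccc(OCc2ccccc2)cc1)N1[C@@H](Cc2ccccc2)CSC1=S
F9 | step 2 | (2S)-2-{(R)-[4-(benzyloxy)phenyl](hydroxy)methyl}-1,4-bis[(4S)-4-benzyl-2-thioxo-1,3-thiazolidin-3-yl]butane-1,4-dione | O=C(C[C@H](C(=O)N1[C@@H](Cc2ccccc2)CSC1=S)[C@@H](O)c1ccc(OCc2ccccc2)cc1)N1[C@@H](Cc2ccccc2)CSC1=S
A1 | direct plan | benzyl (2R,3R)-5,7-bis(benzyloxy)-3-bromo-2-(4-methoxyphenyl)-4-oxochromane-3-carboxylate | COc1ccc([C@H]2Oc3cc(OCc4ccccc4)cc(OCc4ccccc4)c3C(=O)[C@@]2(Br)C(=O)OCc2ccccc2)cc1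
A2 | direct plan | tert-butyl({(2R)-5,7-bis(benzyloxy)-2-[4-(benzyloxy)phenyl]-2H-chromen-4-yl}oxy)dimethylsilane | C1=C(O[Si](C)(C)C(C)(C)C)c2c(OCc3ccccc3)cc(OCc3ccccc3)cc2O[C@H]1c1ccc(OCc2ccccc2)cc1
A3 | direct plan | benzyl (2R,3S)-5,7-bis(benzyloxy)-3-{(2R,3S)-5,7-bis(benzyloxy)-2-[4-(benzyloxy)phenyl]-4-oxochroman-3-yl}-2-(4-methoxyphenyl)-4-oxochromane-3-carboxylate | COc1ccc([C@H]2Oc3cc(OCc4ccccc4)cc(OCc4ccccc4)c3C(=O)[C@]2(C(=O)OCc2ccccc2)[C@@H]2C(=O)c3c(OCc4ccccc4)cc(OCc4ccccc4)cc3O[C@H]2c2ccc(OCc3ccccc3)cc2)cc1
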